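**Assumption:** germacrane numbering is used (lactone oxygen on C6, lactone carbonyl C12, ester on C3, hydroxyl on C9). The SMILES is read as 3S,6R,7S,9S,11R, 1(10)Z, 4E with an (R)-2-methylbutanoate, which makes the γ-lactone all-cis (C5, C8 and the C11 methyl on one face).

**Retrosynthetic overview**
1. C9 carbinol: ketoreductase reduction of the ten-membered enone; enone from oxidation of the Nozaki–Hiyama–Kishi (NHK) product (C9–C10 bond, carbocycle formed second).
2. C3 ester: Yamaguchi coupling with (R)-2-methylbutanoic acid (Ru-catalysed asymmetric hydrogenation of tiglic acid); C9–OH freed by a lipase.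
3. C1–C5: Stork–Zhao olefination (Z-vinyl iodide), Keck allylation (C3), Wittig reaction (E-C4=C5) on a lactone aldehyde.
4. All-cis γ-lactone (ring formed first): face-selective hydrogenation of a butenolide made by carbomagnesiation/carboxylation of a propargylic alcohol.
5. First main-chain stereocentre (C6): asymmetric transfer hydrogenation of an achiral ynone.

**Route**

Step 1
Reactants: 1 tiglic acid
Product: 2 (R)-2-methylbutanoic acid
Conditions: H2 (4 atm), Ru(OAc)2[(R)-H8-BINAP] (0.5 mol%), MeOH, 20 °C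
Reagents that add atoms: none
Why: Asymmetric hydrogenation of an α,β-unsaturated acid; the carboxylate-bound Ru–diphosphine delivers H2 to one enantioface and the (R)-ligand gives the (R)-acid (about 97% ee expected).

Step 2
Reactants: 3 methyl glycolate
Product: 4 methyl 2-[(triisopropylsilyl)oxy]acetate
Conditions: TIPSCl, imidazole, DMF, 0 °C to rt
Reagents that add atoms: triisopropylsilyl chloride, CC(C)[Si](Cl)(C(C)C)C(C)C
Why: Standard silylation; TIPS survives Grignard reagents, resists silyl migration and has no arene for Rh to reduce in step 10.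

Step 3
Reactants: 4 methyl 2-[(triisopropylsilyl)oxy]acetate
Product: 5 N-methoxy-N-methyl-2-[(triisopropylsilyl)oxy]acetamide
Conditions: MeNH(OMe)·HCl, iPrMgCl, THF, −20 °C
Reagents that add atoms: N,O-dimethylhydroxylamine hydrochloride, CNOC.Cl
Why: Weinreb amide formation by aminolysis of the ester with the chloromagnesium amide.

Step 4
Reactants: 5 N-methoxy-N-methyl-2-[(triisopropylsilyl)oxy]acetamide; 6 1-propynylmagnesium bromide
Product: 7 1-[(triisopropylsilyl)oxy]pent-3-yn-2-one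
Conditions: THF, 0 °C
Reagents that add atoms: 1-propynylmagnesium bromide (6), CC#C[Mg]Br
Why: Weinreb ketone synthesis; the chelated tetrahedral intermediate stops over-addition, so no stereocentre exists before step 5.

Step 5
Reactants: 7 1-[(triisopropylsilyl)oxy]pent-3-yn-2-one
Product: 8 (R)-1-[(triisopropylsilyl)oxy]pent-3-yn-2-ol
Conditions: Ru[(S,S)-TsDPEN](p-cymene) (1 mol%), iPrOH, rt
Reagents that add atoms: none
Why: Noyori asymmetric transfer hydrogenation of an ynone; the (S,S)-catalyst, by analogy with simple ynones, delivers hydride with the alkynyl group in the arene-recognition site, setting C6 as R (CH2OSi outranks the alkyne).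

Step 6
Reactants: 8 (R)-1-[(triisopropylsilyl)oxy]pent-3-yn-2-ol; 9 allylmagnesium chloride; 10 carbon dioxide
Product: 13 (R)-3-methyl-4-(prop-2-enyl)-5-{[(triisopropylsilyl)oxy]methyl}furan-2(5H)-one, via oxamagnesacycle 11 (not isolated), via hydroxy acid 12 (not isolated)
Conditions: allylMgCl (3.5 equiv), THF, rt to 50 °C; CO2, −20 °C to rt; 1 M HCl
Reagents that add atoms: allylmagnesium chloride (9), C=CC[Mg]Cl; carbon dioxide (10), O=C=O
Why: Alkoxide-directed anti-carbomagnesiation puts allyl on the proximal alkyne carbon and Mg on the distal carbon cis to the carbinol (five-membered chelate); carboxylation and lactonisation of the Z-hydroxy acid give the butenolide with C6 untouched.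

Step 7
Reactants: 13 (R)-3-methyl-4-(prop-2-enyl)-5-{[(triisopropylsilyl)oxy]methyl}furan-2(5H)-one
Product: 15 2-[(2R)-4-methyl-5-oxo-2-{[(triisopropylsilyl)oxy]methyl}-2,5-dihydrofuran-3-yl]acetaldehyde, via diol 14 (not isolated)
Conditions: OsO4 (2 mol%), NMO, acetone/H2O, rt; then NaIO4, 0 °C
Reagents that add atoms: OsO4, O=[Os](=O)(=O)=O; N-methylmorpholine N-oxide, C[N+]1([O-])CCOCC1
Why: Upjohn dihydroxylation and periodate cleavage; OsO4 takes only the monosubstituted alkene because the tetrasubstituted, electron-poor butenolide alkene is inert (aldehyde used crude at once).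

Step 8
Reactants: 15 2-[(2R)-4-methyl-5-oxo-2-{[(triisopropylsilyl)oxy]methyl}-2,5-dihydrofuran-3-yl]acetaldehyde
Product: 16 (R)-4-(2-hydroxyethyl)-3-methyl-5-{[(triisopropylsilyl)oxy]methyl}furan-2(5H)-one
Conditions: NaBH4, MeOH, −20 °C
Reagents that add atoms: none
Why: Chemoselective borohydride reduction of the aldehyde; the hindered butenolide is not reduced at low temperature.

Step 9
Reactants: 16 (R)-4-(2-hydroxyethyl)-3-methyl-5-{[(triisopropylsilyl)oxy]methyl}furan-2(5H)-one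
Product: 17 2-[(2R)-4-methyl-5-oxo-2-{[(triisopropylsilyl)oxy]methyl}-2,5-dihydrofuran-3-yl]ethyl acetate
Conditions: Ac2O, pyridine, DMAP (cat.), CH2Cl2, 0 °C
Reagents that add atoms: acetic anhydride, CC(=O)OC(C)=O
Why: DMAP-catalysed acetylation; the acetate masks C9–OH until the enzymatic release in step 20.

Step 10
Reactants: 17 2-[(2R)-4-methyl-5-oxo-2-{[(triisopropylsilyl)oxy]methyl}-2,5-dihydrofuran-3-yl]ethyl acetate
Product: 18 2-[(2R,3S,4R)-4-methyl-5-oxo-2-{[(triisopropylsilyl)oxy]methyl}oxolan-3-yl]ethyl acetate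
Conditions: H2 (60 bar), Rh/Al2O3 (5 wt% Rh), EtOAc, rt
Reagents that add atoms: none
Why: Heterogeneous syn-hydrogenation of the tetrasubstituted butenolide from the face opposite the C6 CH2OTIPS group sets C7 (S) and C11 (R) in one step (all-cis lactone); Rh avoids hydrogenolysis of the allylic C–O bond.

Step 11
Reactants: 18 2-[(2R,3S,4R)-4-methyl-5-oxo-2-{[(triisopropylsilyl)oxy]methyl}oxolan-3-yl]ethyl acetate
Product: 19 2-[(2R,3S,4R)-2-(hydroxymethyl)-4-methyl-5-oxooxolan-3-yl]ethyl acetate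
Conditions: 48% aq. HF, MeCN, 0 °C to rt
Reagents that add atoms: none
Why: Acidic fluoride desilylation; acetate and lactone are stable and no base touches the epimerisable C11.

Step 12
Reactants: 19 2-[(2R,3S,4R)-2-(hydroxymethyl)-4-methyl-5-oxooxolan-3-yl]ethyl acetate
Product: 20 2-[(2R,3S,4R)-2-formyl-4-methyl-5-oxooxolan-3-yl]ethyl acetate
Conditions: Dess–Martin periodinane, CH2Cl2, 0 °C to rt
Reagents that add atoms: none
Why: Dess–Martin oxidation under non-basic conditions, so the α-oxygenated aldehyde keeps C6 (used crude).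

Step 13
Reactants: 20 2-[(2R,3S,4R)-2-formyl-4-methyl-5-oxooxolan-3-yl]ethyl acetate; 21 2-(triphenylphosphoranylidene)propanal
Product: 22 2-{(2R,3S,4R)-4-methyl-2-[(E)-2-methyl-3-oxoprop-1-enyl]-5-oxooxolan-3-yl}ethyl acetate
Conditions: toluene, 70 °C
Reagents that add atoms: 2-(triphenylphosphoranylidene)propanal (21), CC(C=O)=P(c1ccccc1)(c1ccccc1)c1ccccc1
Why: Wittig olefination with a stabilised formyl ylide gives the E trisubstituted enal (C4=C5) under thermodynamic control; the ylide is too weakly basic to epimerise C6 or C11.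

Step 14
Reactants: 22 2-{(2R,3S,4R)-4-methyl-2-[(E)-2-methyl-3-oxoprop-1-enyl]-5-oxooxolan-3-yl}ethyl acetate; 23 allyltributylstannane
Product: 24 2-{(2R,3S,4R)-2-[(1E,3S)-3-hydroxy-2-methylhexa-1,5-dienyl]-4-methyl-5-oxooxolan-3-yl}ethyl acetate
Conditions: Ti(OiPr)4 (10 mol%), (S)-BINOL (20 mol%), 4 Å MS, CH2Cl2, −20 °C, 72 h
Reagents that add atoms: allyltributylstannane (23), C=CC[Sn](CCCC)(CCCC)CCCC
Why: Keck asymmetric allylation; the (S)-BINOL–Ti Lewis acid blocks one face of the enal, so 1,2-allyl transfer sets C3 as S under catalyst control (the remote lactone centres exert no bias).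

Step 15
Reactants: 24 2-{(2R,3S,4R)-2-[(1E,3S)-3-hydroxy-2-methylhexa-1,5-dienyl]-4-methyl-5-oxooxolan-3-yl}ethyl acetate
Product: 25 2-{(2R,3S,4R)-2-[(1E,3S)-3-[(tert-butyldimethylsilyl)oxy]-2-methylhexa-1,5-dienyl]-4-methyl-5-oxooxolan-3-yl}ethyl acetate
Conditions: TBSOTf, 2,6-lutidine, CH2Cl2, −78 °C
Reagents that add atoms: tert-butyldimethylsilyl triflate, CC(C)(C)[Si](C)(C)OS(=O)(=O)C(F)(F)F
Why: Silylation of the allylic alcohol; a silyl ether (not the ester) is carried through the basic ylide step to avoid β-elimination.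

Step 16
Reactants: 25 2-{(2R,3S,4R)-2-[(1E,3S)-3-[(tert-butyldimethylsilyl)oxy]-2-methylhexa-1,5-dienyl]-4-methyl-5-oxooxolan-3-yl}ethyl acetate
Product: 27 2-{(2R,3S,4R)-2-[(1E,3S)-3-[(tert-butyldimethylsilyl)oxy]-2-methyl-5-oxopent-1-enyl]-4-methyl-5-oxooxolan-3-yl}ethyl acetate, via diol 26 (not isolated)
Conditions: OsO4 (2 mol%), NMO, acetone/H2O, 0 °C to rt; then NaIO4
Reagents that add atoms: OsO4, O=[Os](=O)(=O)=O; N-methylmorpholine N-oxide, C[N+]1([O-])CCOCC1
Why: Upjohn dihydroxylation and periodate cleavage; the terminal alkene reacts in preference to the hindered C4=C5 alkene, which is deactivated by two allylic oxygens.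

Step 17
Reactants: 27 2-{(2R,3S,4R)-2-[(1E,3S)-3-[(tert-butyldimethylsilyl)oxy]-2-methyl-5-oxopent-1-enyl]-4-methyl-5-oxooxolan-3-yl}ethyl acetate; 28 ethyltriphenylphosphonium iodide
Product: 29 2-{(2R,3S,4R)-2-[(1E,3S,5Z)-3-[(tert-butyldimethylsilyl)oxy]-6-iodo-2-methylhepta-1,5-dienyl]-4-methyl-5-oxooxolan-3-yl}ethyl acetate
Conditions: 28, n-BuLi, THF; I2, −78 °C; NaHMDS, −20 °C; then 27, −78 to −20 °C
Reagents that add atoms: ethyltriphenylphosphonium iodide (28), CC[P+](c1ccccc1)(c1ccccc1)c1ccccc1.[I-]; iodine, II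
Why: Stork–Zhao olefination; the non-stabilised α-iodo ylide reacts under kinetic control to give the Z-2-iodoalkene (iodine cis to the chain), fixing the C1=C10 geometry, and is not basic enough to enolise the lactone.

Step 18
Reactants: 29 2-{(2R,3S,4R)-2-[(1E,3S,5Z)-3-[(tert-butyldimethylsilyl)oxy]-6-iodo-2-methylhepta-1,5-dienyl]-4-methyl-5-oxooxolan-3-yl}ethyl acetate
Product: 30 2-{(2R,3S,4R)-2-[(1E,3S,5Z)-3-hydroxy-6-iodo-2-methylhepta-1,5-dienyl]-4-methyl-5-oxooxolan-3-yl}ethyl acetate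
Conditions: HF·pyridine, pyridine, THF, 0 °C to rt
Reagents that add atoms: none
Why: Buffered fluoride desilylation; acetate, lactone and vinyl iodide are untouched and no other silyl group is present.

Step 19
Reactants: 30 2-{(2R,3S,4R)-2-[(1E,3S,5Z)-3-hydroxy-6-iodo-2-methylhepta-1,5-dienyl]-4-methyl-5-oxooxolan-3-yl}ethyl acetate; 2 (R)-2-methylbutanoic acid
Product: 32 (1E,3S,5Z)-1-[(2R,3S,4R)-3-(2-acetoxyethyl)-4-methyl-5-oxooxolan-2-yl]-6-iodo-2-methylhepta-1,5-dien-3-yl (2R)-2-methylbutanoate, via mixed anhydride 31 (not isolated)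
Conditions: 2, 2,4,6-trichlorobenzoyl chloride, Et3N, THF, rt; then 30, DMAP, toluene, rt
Reagents that add atoms: (R)-2-methylbutanoic acid (2), CC[C@@H](C)C(=O)O; 2,4,6-trichlorobenzoyl chloride (into intermediate 31 only), O=C(Cl)c1c(Cl)cc(Cl)cc1Cl
Why: Yamaguchi esterification; DMAP attacks the unhindered acyl of the mixed anhydride and the simple α-alkyl acid is expected not to racemise under these conditions.

Step 20
Reactants: 32 (1E,3S,5Z)-1-[(2R,3S,4R)-3-(2-acetoxyethyl)-4-methyl-5-oxooxolan-2-yl]-6-iodo-2-methylhepta-1,5-dien-3-yl (2R)-2-methylbutanoate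
Product: 33 (1E,3S,5Z)-1-[(2R,3S,4R)-3-(2-hydroxyethyl)-4-methyl-5-oxooxolan-2-yl]-6-iodo-2-methylhepta-1,5-dien-3-yl (2R)-2-methylbutanoate
Conditions: lipase (Candida antarctica lipase B, immobilised), pH 7 phosphate buffer/MTBE, 30 °C
Reagents that add atoms: none
Why: Lipase-catalysed hydrolysis takes the unhindered primary acetate far faster than the α-branched secondary ester or the lactone, and the neutral pH protects C11 and the acyl stereocentre, which chemical deacetylation would endanger.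

Step 21
Reactants: 33 (1E,3S,5Z)-1-[(2R,3S,4R)-3-(2-hydroxyethyl)-4-methyl-5-oxooxolan-2-yl]-6-iodo-2-methylhepta-1,5-dien-3-yl (2R)-2-methylbutanoate
Product: 34 (1E,3S,5Z)-6-iodo-2-methyl-1-[(2R,3S,4R)-4-methyl-5-oxo-3-(2-oxoethyl)oxolan-2-yl]hepta-1,5-dien-3-yl (2R)-2-methylbutanoate
Conditions: Dess–Martin periodinane, CH2Cl2, 0 °C to rt
Reagents that add atoms: none
Why: Dess–Martin oxidation of the primary alcohol; vinyl iodide and esters are inert.

Step 22
Reactants: 34 (1E,3S,5Z)-6-iodo-2-methyl-1-[(2R,3S,4R)-4-methyl-5-oxo-3-(2-oxoethyl)oxolan-2-yl]hepta-1,5-dien-3-yl (2R)-2-methylbutanoate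
Product: 35 (3R,3aS,5RS,6Z,9S,10E,11aR)-5-hydroxy-3,6,10-trimethyl-2-oxo-2,3,3a,4,5,8,9,11a-octahydrocyclodeca[b]furan-9-yl (2R)-2-methylbutanoate (C9 epimers)
Conditions: CrCl2 (8 equiv), NiCl2 (1 mol% of Cr), degassed DMSO, rt, 2 mM, syringe-pump addition
Reagents that add atoms: none
Why: NHK macrocyclisation; zerovalent nickel inserts into the C–I bond, the alkenyl group passes to trivalent chromium and adds only to the aldehyde with retention of the Z geometry, closing the ten-membered ring; no bias at C9 is assumed and both epimers are converged in steps 23 and 24.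

Step 23
Reactants: 35 (C9-epimeric macrocyclic allylic alcohols)
Product: 36 (3R,3aS,6Z,9S,10E,11aR)-3,6,10-trimethyl-2,5-dioxo-2,3,3a,4,5,8,9,11a-octahydrocyclodeca[b]furan-9-yl (2R)-2-methylbutanoate
Conditions: Dess–Martin periodinane, CH2Cl2, 0 °C
Reagents that add atoms: none
Why: Dess–Martin oxidation erases the uncontrolled C9 centre under neutral conditions that avoid γ-deprotonation and loss of the C3 ester.

Step 24
Reactants: 36 (macrocyclic Z-enone)
Product: 37 (3R,3aS,5S,6Z,9S,10E,11aR)-5-hydroxy-3,6,10-trimethyl-2-oxo-2,3,3a,4,5,8,9,11a-octahydrocyclodeca[b]furan-9-yl (2R)-2-methylbutanoate (target)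
Conditions: ketoreductase (S-selective variant from panel screening, NADPH-dependent), NADP+ (cat.), iPrOH (10% v/v), pH 7 phosphate buffer, DMSO (5%), 30 °C
Reagents that add atoms: none
Why: Ketoreductase-catalysed 1,2-reduction; the active site delivers hydride from NADPH to one carbonyl face, setting C9 as S under enzyme control at neutral pH, so the esters, C11 and the alkenes are untouched.

**Compound list**
1 | tiglic acid, (E)-2-methylbut-2-enoic acid | C/C=C(\C)C(=O)O | starting material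
2 | (R)-2-methylbutanoic acid | CC[C@@H](C)C(=O)O | intermediate
3 | methyl glycolate | COC(=O)CO | starting material
4 | methyl 2-[(triisopropylsilyl)oxy]acetate | COC(=O)CO[Si](C(C)C)(C(C)C)C(C)C | intermediate
5 | N-methoxy-N-methyl-2-[(triisopropylsilyl)oxy]acetamide | CON(C)C(=O)CO[Si](C(C)C)(C(C)C)C(C)C | intermediate
6 | 1-propynylmagnesium bromide | CC#C[Mg]Br | starting material
7 | 1-[(triisopropylsilyl)oxy]pent-3-yn-2-one | CC#CC(=O)CO[Si](C(C)C)(C(C)C)C(C)C | intermediate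
8 | (R)-1-[(triisopropylsilyl)oxy]pent-3-yn-2-ol | CC#C[C@@H](O)CO[Si](C(C)C)(C(C)C)C(C)C | intermediate
9 | allylmagnesium chloride | C=CC[Mg]Cl | starting material
10 | carbon dioxide | O=C=O | starting material
11 | (5R)-3-methyl-4-(prop-2-enyl)-5-{[(triisopropylsilyl)oxy]methyl}-2,5-dihydro-1,2-oxamagnesole (not isolated) | CC1=C(CC=C)[C@H](CO[Si](C(C)C)(C(C)C)C(C)C)O[Mg]1 | intermediate
12 | (2Z,4R)-4-hydroxy-2-methyl-3-(prop-2-enyl)-5-[(triisopropylsilyl)oxy]pent-2-enoic acid (not isolated) | C/C(C(=O)O)=C(\CC=C)[C@@H](O)CO[Si](C(C)C)(C(C)C)C(C)C | intermediate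
13 | (R)-3-methyl-4-(prop-2-enyl)-5-{[(triisopropylsilyl)oxy]methyl}furan-2(5H)-one | C=CCC1=C(C)C(=O)O[C@H]1CO[Si](C(C)C)(C(C)C)C(C)C | intermediate
14 | (5R)-4-(2,3-dihydroxypropyl)-3-methyl-5-{[(triisopropylsilyl)oxy]methyl}furan-2(5H)-one, both carbinol epimers (not isolated) | OCC(O)CC1=C(C)C(=O)O[C@H]1CO[Si](C(C)C)(C(C)C)C(C)C | intermediate
15 | 2-[(2R)-4-methyl-5-oxo-2-{[(triisopropylsilyl)oxy]methyl}-2,5-dihydrofuran-3-yl]acetaldehyde | O=CCC1=C(C)C(=O)O[C@H]1CO[Si](C(C)C)(C(C)C)C(C)C | intermediate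
16 | (R)-4-(2-hydroxyethyl)-3-methyl-5-{[(triisopropylsilyl)oxy]methyl}furan-2(5H)-one | OCCC1=C(C)C(=O)O[C@H]1CO[Si](C(C)C)(C(C)C)C(C)C | intermediate
17 | 2-[(2R)-4-methyl-5-oxo-2-{[(triisopropylsilyl)oxy]methyl}-2,5-dihydrofuran-3-yl]ethyl acetate | CC(=O)OCCC1=C(C)C(=O)O[C@H]1CO[Si](C(C)C)(C(C)C)C(C)C | intermediate
18 | 2-[(2R,3S,4R)-4-methyl-5-oxo-2-{[(triisopropylsilyl)oxy]methyl}oxolan-3-yl]ethyl acetate (all-cis) | CC(=O)OCC[C@@H]1[C@H](CO[Si](C(C)C)(C(C)C)C(C)C)OC(=O)[C@@H]1C | intermediate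
19 | 2-[(2R,3S,4R)-2-(hydroxymethyl)-4-methyl-5-oxooxolan-3-yl]ethyl acetate | CC(=O)OCC[C@@H]1[C@H](CO)OC(=O)[C@@H]1C | intermediate
20 | 2-[(2R,3S,4R)-2-formyl-4-methyl-5-oxooxolan-3-yl]ethyl acetate | CC(=O)OCC[C@@H]1[C@H](C=O)OC(=O)[C@@H]1C | intermediate
21 | 2-(triphenylphosphoranylidene)propanal | CC(C=O)=P(c1ccccc1)(c1ccccc1)c1ccccc1 | starting material
22 | 2-{(2R,3S,4R)-4-methyl-2-[(E)-2-methyl-3-oxoprop-1-enyl]-5-oxooxolan-3-yl}ethyl acetate | CC(=O)OCC[C@@H]1[C@H](/C=C(\C)C=O)OC(=O)[C@@H]1C | intermediate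
23 | allyltributylstannane | C=CC[Sn](CCCC)(CCCC)CCCC | starting material
24 | 2-{(2R,3S,4R)-2-[(1E,3S)-3-hydroxy-2-methylhexa-1,5-dienyl]-4-methyl-5-oxooxolan-3-yl}ethyl acetate | CC(=O)OCC[C@@H]1[C@H](/C=C(\C)[C@@H](O)CC=C)OC(=O)[C@@H]1C | intermediate
25 | 2-{(2R,3S,4R)-2-[(1E,3S)-3-[(tert-butyldimethylsilyl)oxy]-2-methylhexa-1,5-dienyl]-4-methyl-5-oxooxolan-3-yl}ethyl acetate | CC(=O)OCC[C@@H]1[C@H](/C=C(\C)[C@@H](O[Si](C)(C)C(C)(C)C)CC=C)OC(=O)[C@@H]1C | intermediate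
26 | 2-{(2R,3S,4R)-2-[(1E,3S)-3-[(tert-butyldimethylsilyl)oxy]-5,6-dihydroxy-2-methylhex-1-enyl]-4-methyl-5-oxooxolan-3-yl}ethyl acetate, both C5' epimers (not isolated) | CC(=O)OCC[C@@H]1[C@H](/C=C(\C)[C@@H](O[Si](C)(C)C(C)(C)C)CC(O)CO)OC(=O)[C@@H]1C | intermediate
27 | 2-{(2R,3S,4R)-2-[(1E,3S)-3-[(tert-butyldimethylsilyl)oxy]-2-methyl-5-oxopent-1-enyl]-4-methyl-5-oxooxolan-3-yl}ethyl acetate | CC(=O)OCC[C@@H]1[C@H](/C=C(\C)[C@@H](O[Si](C)(C)C(C)(C)C)CC=O)OC(=O)[C@@H]1C | intermediate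
28 | ethyltriphenylphosphonium iodide | CC[P+](c1ccccc1)(c1ccccc1)c1ccccc1.[I-] | starting material
29 | 2-{(2R,3S,4R)-2-[(1E,3S,5Z)-3-[(tert-butyldimethylsilyl)oxy]-6-iodo-2-methylhepta-1,5-dienyl]-4-methyl-5-oxooxolan-3-yl}ethyl acetate | CC(=O)OCC[C@@H]1[C@H](/C=C(\C)[C@@H](O[Si](C)(C)C(C)(C)C)C/C=C(/C)I)OC(=O)[C@@H]1C | intermediate
30 | 2-{(2R,3S,4R)-2-[(1E,3S,5Z)-3-hydroxy-6-iodo-2-methylhepta-1,5-dienyl]-4-methyl-5-oxooxolan-3-yl}ethyl acetate | CC(=O)OCC[C@@H]1[C@H](/C=C(\C)[C@@H](O)C/C=C(/C)I)OC(=O)[C@@H]1C | intermediate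
31 | (2R)-2-methylbutanoic 2,4,6-trichlorobenzoic anhydride (not isolated) | CC[C@@H](C)C(=O)OC(=O)c1c(Cl)cc(Cl)cc1Cl | intermediate
32 | (1E,3S,5Z)-1-[(2R,3S,4R)-3-(2-acetoxyethyl)-4-methyl-5-oxooxolan-2-yl]-6-iodo-2-methylhepta-1,5-dien-3-yl (2R)-2-methylbutanoate | CC(=O)OCC[C@@H]1[C@H](/C=C(\C)[C@@H](OC(=O)[C@H](C)CC)C/C=C(/C)I)OC(=O)[C@@H]1C | intermediate
33 | (1E,3S,5Z)-1-[(2R,3S,4R)-3-(2-hydroxyethyl)-4-methyl-5-oxooxolan-2-yl]-6-iodo-2-methylhepta-1,5-dien-3-yl (2R)-2-methylbutanoate | OCC[C@@H]1[C@H](/C=C(\C)[C@@H](OC(=O)[C@H](C)CC)C/C=C(/C)I)OC(=O)[C@@H]1C | intermediate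
34 | (1E,3S,5Z)-6-iodo-2-methyl-1-[(2R,3S,4R)-4-methyl-5-oxo-3-(2-oxoethyl)oxolan-2-yl]hepta-1,5-dien-3-yl (2R)-2-methylbutanoate | O=CC[C@@H]1[C@H](/C=C(\C)[C@@H](OC(=O)[C@H](C)CC)C/C=C(/C)I)OC(=O)[C@@H]1C | intermediate
35 | (3R,3aS,5RS,6Z,9S,10E,11aR)-5-hydroxy-3,6,10-trimethyl-2-oxo-2,3,3a,4,5,8,9,11a-octahydrocyclodeca[b]furan-9-yl (2R)-2-methylbutanoate, C9 epimers in germacrane numbering | CC[C@@H](C)C(=O)O[C@H]1C/C=C(/C)C(O)C[C@@H]2[C@H](/C=C/1C)OC(=O)[C@@H]2C | intermediate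
36 | (3R,3aS,6Z,9S,10E,11aR)-3,6,10-trimethyl-2,5-dioxo-2,3,3a,4,5,8,9,11a-octahydrocyclodeca[b]furan-9-yl (2R)-2-methylbutanoate | CC[C@@H](C)C(=O)O[C@H]1C/C=C(/C)C(=O)C[C@@H]2[C@H](/C=C/1C)OC(=O)[C@@H]2C | intermediate
37 | (3R,3aS,5S,6Z,9S,10E,11aR)-5-hydroxy-3,6,10-trimethyl-2-oxo-2,3,3a,4,5,8,9,11a-octahydrocyclodeca[b]furan-9-yl (2R)-2-methylbutanoate; germacrane numbering 3S,6R,7S,9S,11R, 1(10)Z,4E | CC[C@@H](C)C(=O)O[C@H]1C/C=C(/C)[C@@H](O)C[C@@H]2[C@H](/C=C/1C)OC(=O)[C@@H]2C | target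

**Totals**
Total step count: 24. Longest linear sequence: 23 steps (steps 2 to 24, from methyl glycolate); step 1 is a one-step side branch that joins at step 19.

**Three steps most likely to fail**

Step 22 (NHK closure of the ten-membered ring; transannular strain and oligomerisation are the risks). The fallback sets out from 24 and returns at 36, closing the ring by metathesis at C1=C10 instead. Alcohol 24 is acylated with mixed anhydride 31 (DMAP, toluene) to give (1E,3S)-1-[(2R,3S,4R)-3-(2-acetoxyethyl)-4-methyl-5-oxooxolan-2-yl]-2-methylhexa-1,5-dien-3-yl (2R)-2-methylbutanoate F2. Lipase deacetylation as in step 20 gives (1E,3S)-1-[(2R,3S,4R)-3-(2-hydroxyethyl)-4-methyl-5-oxooxolan-2-yl]-2-methylhexa-1,5-dien-3-yl (2R)-2-methylbutanoate F3. Dess–Martin oxidation gives (1E,3S)-2-methyl-1-[(2R,3S,4R)-4-methyl-5-oxo-3-(2-oxoethyl)oxolan-2-yl]hexa-1,5-dien-3-yl (2R)-2-methylbutanoate F4. Intermolecular NHK addition of 2-bromopropene (CrCl2, NiCl2 cat., DMF) gives (1E,3S)-1-[(2R,3S,4R)-3-(2-hydroxy-3-methylbut-3-enyl)-4-methyl-5-oxooxolan-2-yl]-2-methylhexa-1,5-dien-3-yl (2R)-2-methylbutanoate F5 as carbinol epimers. A second Dess–Martin oxidation gives (1E,3S)-2-methyl-1-[(2R,3S,4R)-4-methyl-3-(3-methyl-2-oxobut-3-enyl)-5-oxooxolan-2-yl]hexa-1,5-dien-3-yl (2R)-2-methylbutanoate F6. Ring-closing metathesis (second-generation Grubbs catalyst, toluene, 80 °C, 1 mM) then joins C1 to C10 with loss of ethylene; the Z alkene usual for ten-membered ring closure is expected, giving enone 36.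

Step 24 (the ketoreductase may not accept or may poorly discriminate the faces of the macrocyclic enone). The fallback sets out from 36 and returns at 37, replacing biocatalysis by a reagent-controlled chemical hydride transfer. Corey–Bakshi–Shibata reduction with (R)-2-methyl-CBS-oxazaborolidine and catecholborane (toluene, −78 °C), the α-branched alkenyl group acting as the large substituent, gives 37 directly. This fallback makes no new compound (F0).

Step 6 (the thermal allylmagnesiation of a hindered secondary propargylic alkoxide and the CO2 capture may be sluggish). The fallback sets out from 8 and returns at 13, separating the C–C bond formation from the introduction of the carbonyl carbon. Copper-catalysed anti-allylmagnesiation (allylMgCl, CuI 10 mol%, Et2O/THF, −10 °C to rt) followed by iodine quench gives (2R,3Z)-4-iodo-3-(prop-2-enyl)-1-[(triisopropylsilyl)oxy]pent-3-en-2-ol F1. Palladium-catalysed cyclocarbonylation (PdCl2(PPh3)2, CO 1 atm, Et3N, DMF, 60 °C) then inserts CO into the C–I bond and lactonises onto the cis hydroxyl to give butenolide 13.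

**Further compounds**
F1 | step 6 | (2R,3Z)-4-iodo-3-(prop-2-enyl)-1-[(triisopropylsilyl)oxy]pent-3-en-2-ol | C/C(I)=C(\CC=C)[C@@H](O)CO[Si](C(C)C)(C(C)C)C(C)C
F2 | step 22 | (1E,3S)-1-[(2R,3S,4R)-3-(2-acetoxyethyl)-4-methyl-5-oxooxolan-2-yl]-2-methylhexa-1,5-dien-3-yl (2R)-2-methylbutanoate | CC(=O)OCC[C@@H]1[C@H](/C=C(\C)[C@@H](OC(=O)[C@H](C)CC)CC=C)OC(=O)[C@@H]1C
F3 | step 22 | (1E,3S)-1-[(2R,3S,4R)-3-(2-hydroxyethyl)-4-methyl-5-oxooxolan-2-yl]-2-methylhexa-1,5-dien-3-yl (2R)-2-methylbutanoate | OCC[C@@H]1[C@H](/C=C(\C)[C@@H](OC(=O)[C@H](C)CC)CC=C)OC(=O)[C@@H]1C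
F4 | step 22 | (1E,3S)-2-methyl-1-[(2R,3S,4R)-4-methyl-5-oxo-3-(2-oxoethyl)oxolan-2-yl]hexa-1,5-dien-3-yl (2R)-2-methylbutanoate | O=CC[C@@H]1[C@H](/C=C(\C)[C@@H](OC(=O)[C@H](C)CC)CC=C)OC(=O)[C@@H]1C
F5 | step 22 | (1E,3S)-1-[(2R,3S,4R)-3-(2-hydroxy-3-methylbut-3-enyl)-4-methyl-5-oxooxolan-2-yl]-2-methylhexa-1,5-dien-3-yl (2R)-2-methylbutanoate, carbinol epimers | CC(=C)C(O)C[C@@H]1[C@H](/C=C(\C)[C@@H](OC(=O)[C@H](C)CC)CC=C)OC(=O)[C@@H]1C
F6 | step 22 | (1E,3S)-2-methyl-1-[(2R,3S,4R)-4-methyl-3-(3-methyl-2-oxobut-3-enyl)-5-oxooxolan-2-yl]hexa-1,5-dien-3-yl (2R)-2-methylbutanoate | CC(=C)C(=O)C[C@@H]1[C@H](/C=C(\C)[C@@H](OC(=O)[C@H](C)CC)CC=C)OC(=O)[C@@H]1C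
F0 | step 24 | none | none
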